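- Set the making of partner from gas equal to its use (the steady-state approximation), and reckon the rate of the flask from the partner that this leaves dissolved.

the same everywhere: left-handed substrate 0.18 M; right-handed substrate 0.18 M; gas 6.3 mM (held)
- Wednesday's: free catalyst 3.4 mol%; run made earlier
- Sunday's: free catalyst 7.5 mol%; run made earlier
- flask: free catalyst 5 mol%

- Wednesday's (time / d: left-handed product / %, left-handed substrate / %): 0.250: 5.1, 45.0; 0.625: 12.3, 37.9; 1.25: 23.1, 25.8; 2.08: 36.8, 13.2; 3.00: 44.9, 4.7; 4.00: 49.2, 0.9
- Sunday's (time / d: left-handed product / %, left-handed substrate / %): 0.625: 14.9, 34.9; 1.25: 28.5, 21.6; 1.67: 36.5, 14.1; 2.50: 47.4, 3.0; 3.00: 48.9, 0.8; 4.00: 49.9, 0.4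

(each reading ± 0.5 percentage points)

- free catalyst is single-handed; left-handed substrate and right-handed substrate are mirror images of each other, charged as a racemate, each of them at the stated concentration
- at the start none of partner is dissolved
- what was read earlier has a scatter of 0.5 percentage points, one standard deviation
- steps that have been proposed: partner + free catalyst + left-handed substrate -> free catalyst + left-handed product; partner + free catalyst + right-handed substrate -> free catalyst + right-handed product; gas <-> partner; partner + free catalyst -> spent catalyst

1. factor on the rate of making left-handed product when 30% of the left-handed substrate and right-handed substrate together are converted if free catalyst is charged twice over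
2. factor on the rate when 30% of the left-handed substrate and right-handed substrate together are converted if free catalyst is charged at 1 mol% instead

- Take partner as made at a ceiling rate times the unfilled part of saturation, and as used in proportion to partner times load, where load is the catalyst loading times left-handed substrate as a share of all substrate charged. Then rate = ceiling × load / (load + balance load).
- Up to 1.25 d, Wednesday's run averages 0.0665 M d⁻¹ on a mean load of 0.0129, and Sunday's run averages 0.0821 M d⁻¹ on 0.0268. Sunday's load is 2.08 times Wednesday's, but its rate is 1.23 times.
- Solved for these two pairs, the rule reads 0.105 M d⁻¹ for the gas ceiling, the rate of making partner while none stands dissolved, and 0.00739 for the balance load.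
- Once partner has built up in the flask, the load of 0.0250 gives a slope of 0.0810 M d⁻¹. The knee comes when left-handed substrate falls to 14.8% of the charge, where the rate is half the ceiling, and left-handed product levels off at 0.18 M.
- The conversion of 30% comes before that knee. With all of it put on left-handed substrate, the load is 0.0100, so this reckoning gives 1.27 for the doubled charge and 0.370 for 1 mol%.
- The forecast gives 1.24 (1.12 to 1.38) and 0.38 (0.27 to 0.48), holding that “supply of dissolved partner from the gas is partly limiting”.
- The flask gives 1.18 for the doubled charge and 0.416 for 1 mol%.

    partner + free catalyst + left-handed substrate → free catalyst + left-handed product (k = 2200 M⁻² h⁻¹)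
    partner + free catalyst + right-handed substrate → free catalyst + right-handed product (k = 41.0 M⁻² h⁻¹)
    gas ⇌ partner, rate k3*(csat - [partner]) (kL = 0.650 h⁻¹)
    partner + free catalyst → spent catalyst (k = 0.680 M⁻¹ h⁻¹)

- At 1.40 d the flask makes partner 1.02 times as fast as it uses it, each step taken net. On Sunday's run, between 1.67 d and 2.50 d, the mean load of 0.00641 puts the rule at 0.0488 M d⁻¹, and the readings give 0.0473 M d⁻¹.

The runs were generated by integration with made-up constants; the scatter is artificial.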